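**Retrosynthetic overview**

- Last C=C: the 1,1-disubstituted enone comes from a β-keto tert-butyl ester by acidolysis and decarboxylative Mannich methylenation.
- Key bond and only stereocentre: the CH2–C5 bond of the butenolide, made by a metal-free, cinchona-base-catalysed enantioselective 1,6-addition of an achiral aryloxy β-keto ester to 3-methyl-5-methylidenefuran-2(5H)-one with γ-protonation.
- β-Keto ester: O-alkylation of 7-hydroxy-8-methoxycoumarin with tert-butyl 4-chloroacetoacetate. Acceptor: 3-methylfuran-2(5H)-one by vinylogous Mannich reaction and Hofmann-type elimination.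
- Rings: none is built. The coumarin bicycle and the butenolide ring are bought intact; the butenolide is only transiently aromatised to a 2-oxidofuran in the key step.

Assumption: 1 (daphnetin 8-methyl ether) is taken as a catalogue compound, and step 4 is written for the catalyst pseudoenantiomer that gives the (R) butenolide.

**Route**

Step 1
Reactants: 1 7-hydroxy-8-methoxy-2H-chromen-2-one; 2 tert-butyl 4-chloro-3-oxobutanoate
Product: 3 tert-butyl 4-[(8-methoxy-2-oxo-2H-chromen-7-yl)oxy]-3-oxobutanoate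
Conditions: NaH (2.2 equiv), DMF, 0 °C; then 2 (1.1 equiv), NaI (10 mol %), 0 → 40 °C; aq. HCl
Reagents that add atoms: none
Why: Williamson ether synthesis in which the second equivalent of NaH stores the β-keto ester as its enolate, so the coumarin phenoxide displaces the primary α-keto chloride (SN2, iodide-assisted) without self-condensation of 2.

Step 2
Reactants: 4 3-methylfuran-2(5H)-one
Product: 6 5-[(dimethylamino)methyl]-3-methylfuran-2(5H)-one (racemic), via silyloxyfuran 5 (not isolated)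
Conditions: TBSOTf (1.1 equiv), Et3N (2.5 equiv), CH2Cl2, 0 °C; then [CH2=NMe2]I (1.2 equiv), 0 °C → rt; H2O
Reagents that add atoms: Eschenmoser's salt (N,N-dimethylmethylideneammonium iodide), C=[N+](C)C.[I-]
Why: Silyl dienol ether formation followed by a vinylogous Mukaiyama–Mannich reaction, which occurs at C5 (γ) of 2-silyloxyfurans; the C5 centre formed here is racemic and is removed again in step 3.

Step 3
Reactants: 6 5-[(dimethylamino)methyl]-3-methylfuran-2(5H)-one
Product: 8 3-methyl-5-methylidenefuran-2(5H)-one, via methiodide 7 (not isolated)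
Conditions: MeI (3 equiv), acetone, rt; then satd aq. NaHCO3/CH2Cl2, 0 °C, BHT (trace); dried cold solution used at once
Reagents that add atoms: none
Why: Exhaustive N-methylation then Hofmann-type E1cB elimination through the acidic γ-C–H gives the exocyclic alkene under very mild base, the standard Mannich-base-to-methylidene sequence.

Step 4
Reactants: 3 tert-butyl 4-[(8-methoxy-2-oxo-2H-chromen-7-yl)oxy]-3-oxobutanoate; 8 3-methyl-5-methylidenefuran-2(5H)-one
Product: 9 tert-butyl 4-[(8-methoxy-2-oxo-2H-chromen-7-yl)oxy]-2-{[(2R)-4-methyl-5-oxo-2,5-dihydrofuran-2-yl]methyl}-3-oxobutanoate (both epimers at C2 of the butanoate)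
Conditions: 9-O-(9-phenanthryl)cupreine or 9-O-(9-phenanthryl)cupreidine (10 mol %, pseudoenantiomer giving the (R) centre of 9), 3 (1.3 equiv), CH2Cl2, 4 Å MS, −20 °C, 8 added over 8 h by syringe pump
Reagents that add atoms: none
Why: Proposed new method: the quinuclidine deprotonates β-keto ester 3, the enolate adds 1,6 to the unhindered exocyclic CH2 of 8 (driven by aromatisation of the lactone to a 2-oxidofuran), and the dienolate–quinuclidinium ion pair held by the 6′-OH is protonated at the γ-carbon on one face to set the (R) centre, while the labile C2 centre is irrelevant because step 5 destroys it; closest known reaction types are 6′-OH cinchona-catalysed tandem conjugate addition–enantioselective protonation and cinchona-catalysed enantioselective isomerisation of β,γ- to α,β-butenolides by proton transfer, which passes through the same kind of ion pair.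

Step 5
Reactants: 9 tert-butyl 4-[(8-methoxy-2-oxo-2H-chromen-7-yl)oxy]-2-{[(2R)-4-methyl-5-oxo-2,5-dihydrofuran-2-yl]methyl}-3-oxobutanoate
Product: 12 8-methoxy-7-({3-methylidene-4-[(2R)-4-methyl-5-oxo-2,5-dihydrofuran-2-yl]-2-oxobutyl}oxy)-2H-chromen-2-one, via β-keto acid 10 (not isolated), via Mannich acid 11 (not isolated)
Conditions: TFA/CH2Cl2 (1:3), 0 °C → rt; evaporate; then 37% aq. HCHO, Et2NH (1.1 equiv), THF, 0 °C → rt; dilute HCl wash
Reagents that add atoms: formaldehyde, C=O
Why: tert-Butyl ester acidolysis gives the β-keto acid, whose doubly activated C–H undergoes a Mannich reaction, and the Mannich acid loses CO2 and Et2NH (decarboxylative Mannich methylenation), which can place the C=CH2 only at that carbon and leaves the (R) centre untouched.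

**Compound list**

1 | 7-hydroxy-8-methoxy-2H-chromen-2-one | COc1c(O)ccc2ccc(=O)oc12 | starting material
2 | tert-butyl 4-chloro-3-oxobutanoate | CC(C)(C)OC(=O)CC(=O)CCl | starting material
3 | tert-butyl 4-[(8-methoxy-2-oxo-2H-chromen-7-yl)oxy]-3-oxobutanoate | CC(C)(C)OC(=O)CC(=O)COc1ccc2ccc(=O)oc2c1OC | intermediate
4 | 3-methylfuran-2(5H)-one | CC1=CCOC1=O | starting material
5 | tert-butyl(dimethyl)[(3-methylfuran-2-yl)oxy]silane | Cc1ccoc1O[Si](C)(C)C(C)(C)C | intermediate (not isolated)
6 | 5-[(dimethylamino)methyl]-3-methylfuran-2(5H)-one, racemic | CN(C)CC1C=C(C)C(=O)O1 | intermediate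
7 | N,N,N-trimethyl-1-(4-methyl-5-oxo-2,5-dihydrofuran-2-yl)methanaminium iodide, racemic | C[N+](C)(C)CC1C=C(C)C(=O)O1.[I-] | intermediate (not isolated)
8 | 3-methyl-5-methylidenefuran-2(5H)-one | C=C1C=C(C)C(=O)O1 | intermediate
9 | tert-butyl 4-[(8-methoxy-2-oxo-2H-chromen-7-yl)oxy]-2-{[(2R)-4-methyl-5-oxo-2,5-dihydrofuran-2-yl]methyl}-3-oxobutanoate, epimers at C2 | CC(C)(C)OC(=O)C(C[C@@H]1C=C(C)C(=O)O1)C(=O)COc1ccc2ccc(=O)oc2c1OC | intermediate
10 | 4-[(8-methoxy-2-oxo-2H-chromen-7-yl)oxy]-2-{[(2R)-4-methyl-5-oxo-2,5-dihydrofuran-2-yl]methyl}-3-oxobutanoic acid, epimers at C2 | OC(=O)C(C[C@@H]1C=C(C)C(=O)O1)C(=O)COc1ccc2ccc(=O)oc2c1OC | intermediate (not isolated)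
11 | 2-[(diethylamino)methyl]-4-[(8-methoxy-2-oxo-2H-chromen-7-yl)oxy]-2-{[(2R)-4-methyl-5-oxo-2,5-dihydrofuran-2-yl]methyl}-3-oxobutanoic acid, epimers at C2 | CCN(CC)CC(C[C@@H]1C=C(C)C(=O)O1)(C(=O)O)C(=O)COc1ccc2ccc(=O)oc2c1OC | intermediate (not isolated)
12 | 8-methoxy-7-({3-methylidene-4-[(2R)-4-methyl-5-oxo-2,5-dihydrofuran-2-yl]-2-oxobutyl}oxy)-2H-chromen-2-one | C=C(C[C@@H]1C=C(C)C(=O)O1)C(=O)COc1ccc2ccc(=O)oc2c1OC | target

**Step count**

Total steps: 5. Longest linear sequence: 4 (steps 2, 3, 4, 5, from 4); the coumarin branch is 3 steps (1, 4, 5).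

**Three steps most likely to fail, with fallbacks**

Step 4 (the proposed new 1,6-addition/protonation). Risks are oligomerisation of 8, retro-addition through γ-deprotonation of 9, and insufficient enantioselectivity. The fallback uses known chemistry, sets out from 3 and comes back at 9.
- Et3N-catalysed Michael addition of 3 to acrolein gives tert-butyl 2-{[(8-methoxy-2-oxo-2H-chromen-7-yl)oxy]acetyl}-5-oxopentanoate F1.
- L-Proline-catalysed α-aminoxylation of the aldehyde with nitrosobenzene (CHCl3, 0 °C) gives tert-butyl (4R)-4-(anilinooxy)-2-{[(8-methoxy-2-oxo-2H-chromen-7-yl)oxy]acetyl}-5-oxopentanoate F2, which is not isolated.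
- In the same flask, a Z-selective Horner–Wadsworth–Emmons reaction with ethyl 2-(diphenoxyphosphoryl)propanoate (NaI, DBU, one extra equivalent for the β-keto ester) gives 7-tert-butyl 1-ethyl (2Z,4R)-4-(anilinooxy)-6-{[(8-methoxy-2-oxo-2H-chromen-7-yl)oxy]acetyl}-2-methylhept-2-enedioate F3.
- N–O cleavage with Mo(CO)6 in MeCN–H2O gives 7-tert-butyl 1-ethyl (2Z,4R)-4-hydroxy-6-{[(8-methoxy-2-oxo-2H-chromen-7-yl)oxy]acetyl}-2-methylhept-2-enedioate F4, which lactonises (cat. PPTS) to 9.
- The stereocentre then comes from enamine catalysis (L-proline gives the (R)-aminoxy aldehyde), still metal-free in the asymmetric step and from achiral materials.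

Step 3 (making and handling 8, a protoanemonin-type diene lactone that can dimerise or polymerise). The fallback sets out from 5 (made from 4 as in step 2) and comes back at 8.
- Sc(OTf)3-catalysed vinylogous Mukaiyama aldol reaction of 5 with 37% aq. HCHO in THF gives 5-(hydroxymethyl)-3-methylfuran-2(5H)-one F5.
- Ac2O/pyridine gives the bench-stable, storable precursor (4-methyl-5-oxo-2,5-dihydrofuran-2-yl)methyl acetate F6.
- Et3N (1.05 equiv, CH2Cl2, 0 °C) eliminates acetic acid by E1cB immediately before use; after a cold water wash and drying, the solution of 8 goes straight into step 4.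

Step 5 (decarboxylative Mannich methylenation on the advanced intermediate). Risks are simple decarboxylation without methylenation, amine adducts of the enone, and base-induced erosion of the γ-centre. The fallback sets out from 9 and comes back at 12.
- Aldol reaction of 9 with aq. HCHO (KHCO3, THF, 0 °C) gives tert-butyl 2-(hydroxymethyl)-4-[(8-methoxy-2-oxo-2H-chromen-7-yl)oxy]-2-{[(2R)-4-methyl-5-oxo-2,5-dihydrofuran-2-yl]methyl}-3-oxobutanoate F7.
- TFA/CH2Cl2 gives 2-(hydroxymethyl)-4-[(8-methoxy-2-oxo-2H-chromen-7-yl)oxy]-2-{[(2R)-4-methyl-5-oxo-2,5-dihydrofuran-2-yl]methyl}-3-oxobutanoic acid F8.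
- Amine-free decarboxylative dehydration of this β-hydroxy acid with PPh3/DIAD (THF, 0 °C) gives 12.

**Further compounds**

F1 | step 4 | tert-butyl 2-{[(8-methoxy-2-oxo-2H-chromen-7-yl)oxy]acetyl}-5-oxopentanoate | CC(C)(C)OC(=O)C(CCC=O)C(=O)COc1ccc2ccc(=O)oc2c1OC
F2 | step 4 | tert-butyl (4R)-4-(anilinooxy)-2-{[(8-methoxy-2-oxo-2H-chromen-7-yl)oxy]acetyl}-5-oxopentanoate | CC(C)(C)OC(=O)C(C[C@@H](ONc1ccccc1)C=O)C(=O)COc1ccc2ccc(=O)oc2c1OC
F3 | step 4 | 7-tert-butyl 1-ethyl (2Z,4R)-4-(anilinooxy)-6-{[(8-methoxy-2-oxo-2H-chromen-7-yl)oxy]acetyl}-2-methylhept-2-enedioate | CCOC(=O)/C(C)=C\[C@H](ONc1ccccc1)CC(C(=O)OC(C)(C)C)C(=O)COc1ccc2ccc(=O)oc2c1OC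
F4 | step 4 | 7-tert-butyl 1-ethyl (2Z,4R)-4-hydroxy-6-{[(8-methoxy-2-oxo-2H-chromen-7-yl)oxy]acetyl}-2-methylhept-2-enedioate | CCOC(=O)/C(C)=C\[C@H](O)CC(C(=O)OC(C)(C)C)C(=O)COc1ccc2ccc(=O)oc2c1OC
F5 | step 3 | 5-(hydroxymethyl)-3-methylfuran-2(5H)-one, racemic | CC1=CC(CO)OC1=O
F6 | step 3 | (4-methyl-5-oxo-2,5-dihydrofuran-2-yl)methyl acetate, racemic | CC(=O)OCC1C=C(C)C(=O)O1
F7 | step 5 | tert-butyl 2-(hydroxymethyl)-4-[(8-methoxy-2-oxo-2H-chromen-7-yl)oxy]-2-{[(2R)-4-methyl-5-oxo-2,5-dihydrofuran-2-yl]methyl}-3-oxobutanoate | CC(C)(C)OC(=O)C(CO)(C[C@@H]1C=C(C)C(=O)O1)C(=O)COc1ccc2ccc(=O)oc2c1OC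
F8 | step 5 | 2-(hydroxymethyl)-4-[(8-methoxy-2-oxo-2H-chromen-7-yl)oxy]-2-{[(2R)-4-methyl-5-oxo-2,5-dihydrofuran-2-yl]methyl}-3-oxobutanoic acid | OC(=O)C(CO)(C[C@@H]1C=C(C)C(=O)O1)C(=O)COc1ccc2ccc(=O)oc2c1OC
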